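**Retrosynthetic overview**
1. Target ⇐ its 4'-O-triisopropylsilyl ether; both prenyl groups ⇐ allyl groups by double olefin cross-metathesis with 2-methyl-2-butene.
2. 6,8-Diallyl-7-hydroxyisoflavone ⇐ two rounds of 7-O-allylation and aromatic Claisen rearrangement on the daidzein core (C8 first, then C6).
3. Daidzein core ⇐ 2'-hydroxychalcone by oxidative 1,2-aryl shift, then acid closure of ring C.
4. Chalcone ⇐ intermolecular Claisen–Schmidt aldol condensation of 4-benzyloxy-2-hydroxyacetophenone (ring A) with 4-benzyloxybenzaldehyde (ring B); this is the key C–C bond.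
5. Ring order: rings A and B are bought as arenes; ring C is formed after the aldol and rearrangement; ring A is substituted last.

Assumption: the target has no stereocentre and no E/Z-defined double bond, so the SMILES as given is the one defined compound to be made.

**Step 1**
Reactants: 1 2,4-dihydroxyacetophenone
Product: 2 4-(benzyloxy)-2-hydroxyacetophenone
Conditions: BnBr (1.05 eq), K2CO3 (1.2 eq), acetone, reflux, 6 h
Reagents that add atoms: benzyl bromide, BrCc1ccccc1
Why: Williamson ether synthesis; the 2-OH is hydrogen-bonded to the acetyl carbonyl, so only the 4-OH is alkylated.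

**Step 2**
Reactants: 2 4-(benzyloxy)-2-hydroxyacetophenone; 3 4-(benzyloxy)benzaldehyde
Product: 5 (E)-4,4'-bis(benzyloxy)-2'-hydroxychalcone, via aldol adduct 4 (not isolated)
Conditions: 50% aq. KOH (10 eq), EtOH, rt, 40 h; then ice / 1 M HCl
Reagents that add atoms: none
Why: Claisen–Schmidt (crossed aldol) condensation of the methyl ketone enolate with a non-enolisable aldehyde, followed by E1cB dehydration to the conjugated E-enone; the carbinol centre of 4 is racemic and is lost on dehydration.

**Step 3**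
Reactants: 5 (E)-4,4'-bis(benzyloxy)-2'-hydroxychalcone
Product: 6 1-[4-(benzyloxy)-2-hydroxyphenyl]-2-[4-(benzyloxy)phenyl]-3,3-dimethoxypropan-1-one (racemic)
Conditions: Tl(NO3)3·3H2O (1.1 eq), MeOH/HC(OMe)3 (1:1), rt, 16 h; filter off TlNO3
Reagents that add atoms: methanol, CO
Why: Oxidative 1,2-aryl migration (chalcone-to-isoflavone rearrangement) by trivalent thallium, in which the electron-rich 4-benzyloxyphenyl ring shifts from C-β to C-α and methanol traps the aldehyde carbon as its dimethyl acetal; the new stereocentre is racemic and is erased in step 4.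

**Step 4**
Reactants: 6 1-[4-(benzyloxy)-2-hydroxyphenyl]-2-[4-(benzyloxy)phenyl]-3,3-dimethoxypropan-1-one
Product: 8 7,4'-bis(benzyloxy)isoflavone, via 2-methoxyisoflavanone 7 (not isolated)
Conditions: conc. HCl (10% v/v), MeOH, reflux, 3 h
Reagents that add atoms: none
Why: Acid-catalysed transacetalisation by the 2-hydroxyl closes ring C, and β-elimination of methanol gives the chromen-4-one; benzyl ethers are stable to HCl/MeOH.

**Step 5**
Reactants: 8 7,4'-bis(benzyloxy)isoflavone
Product: 10 daidzein (7,4'-dihydroxyisoflavone), via mono-benzyl ether 9 (not isolated)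
Conditions: H2 (1 atm), 10% Pd/C, THF/MeOH (1:1), rt, stopped at complete debenzylation (TLC)
Reagents that add atoms: none
Why: Catalytic hydrogenolysis of benzyl aryl ethers is much faster than reduction of the conjugated C2=C3 bond of the isoflavone, so stopping at full conversion gives the diphenol.

**Step 6**
Reactants: 10 daidzein
Product: 11 7-(allyloxy)-3-(4-hydroxyphenyl)-4H-chromen-4-one
Conditions: allyl bromide (1.05 eq), K2CO3 (1.1 eq), DMF, rt, 12 h
Reagents that add atoms: allyl bromide, C=CCBr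
Why: Williamson etherification under acidity control; the 7-OH is a vinylogous carboxylic acid (pKa about 7.5) and is ionised and alkylated before the 4'-OH (pKa about 9.5).

**Step 7**
Reactants: 11 7-(allyloxy)-3-(4-hydroxyphenyl)-4H-chromen-4-one
Product: 12 7-(allyloxy)-4'-(triisopropylsilyloxy)isoflavone
Conditions: TIPSCl (1.3 eq), imidazole (2.5 eq), DMF, rt, 6 h
Reagents that add atoms: triisopropylsilyl chloride, CC(C)[Si](Cl)(C(C)C)C(C)C
Why: Imidazole-promoted O-silylation of the only free phenol gives a bulky aryl silyl ether that tolerates carbonate base, 200 °C and ruthenium metathesis and is removed by fluoride without acid.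

**Step 8**
Reactants: 12 7-(allyloxy)-4'-(triisopropylsilyloxy)isoflavone
Product: 14 8-allyl-7-hydroxy-4'-(triisopropylsilyloxy)isoflavone, via cyclohexadienone 13 (not isolated)
Conditions: N,N-diethylaniline, 200 °C, Ar, 5 h
Reagents that add atoms: none
Why: Aromatic Claisen ([3,3]-sigmatropic) rearrangement, which goes to C8 because the C7–C8 bond of a 7-oxychromone has the higher double-bond character; the racemic dienone 13 tautomerises to the phenol.

**Step 9**
Reactants: 14 8-allyl-7-hydroxy-4'-(triisopropylsilyloxy)isoflavone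
Product: 15 8-allyl-7-(allyloxy)-4'-(triisopropylsilyloxy)isoflavone
Conditions: allyl bromide (1.5 eq), K2CO3 (2 eq), dry acetone, reflux, 8 h
Reagents that add atoms: allyl bromide, C=CCBr
Why: Williamson O-allylation of the acidic 7-OH; anhydrous K2CO3 in acetone does not cleave the aryl triisopropylsilyl ether.

**Step 10**
Reactants: 15 8-allyl-7-(allyloxy)-4'-(triisopropylsilyloxy)isoflavone
Product: 17 6,8-diallyl-7-hydroxy-4'-(triisopropylsilyloxy)isoflavone, via cyclohexadienone 16 (not isolated)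
Conditions: N,N-diethylaniline, 210 °C, Ar, 8 h
Reagents that add atoms: none
Why: Second aromatic Claisen rearrangement; with C8 blocked, the only ortho position able to rearomatise is C6, and the basic solvent suppresses cyclisation of the ortho-allyl phenols.

**Step 11**
Reactants: 17 6,8-diallyl-7-hydroxy-4'-(triisopropylsilyloxy)isoflavone
Product: 19 7-hydroxy-6,8-diprenyl-4'-(triisopropylsilyloxy)isoflavone, via mono-prenyl compound 18 (not isolated)
Conditions: second-generation Grubbs catalyst [RuCl2(=CHPh)(PCy3)(1,3-dimesitylimidazolidin-2-ylidene)] (2 × 5 mol%), 1,4-benzoquinone (10 mol%), 2-methyl-2-butene/CH2Cl2 (1:1), 40 °C, sealed tube, 16 h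
Reagents that add atoms: 2-methyl-2-butene, CC=C(C)C
Why: Olefin cross-metathesis of each terminal allyl group with excess 2-methyl-2-butene exchanges =CH2 for =C(CH3)2 with loss of propene; benzoquinone suppresses isomerisation of allyl to propenyl.

**Step 12**
Reactants: 19 7-hydroxy-6,8-diprenyl-4'-(triisopropylsilyloxy)isoflavone
Product: 20 7-hydroxy-3-(4-hydroxyphenyl)-6,8-bis(3-methylbut-2-en-1-yl)-4H-chromen-4-one (target)
Conditions: TBAF (1.1 eq), AcOH (1.1 eq), THF, 0 °C, 30 min
Reagents that add atoms: none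
Why: Fluoride-mediated desilylation (Si–F bond formation) under buffered, non-acidic conditions, so the ortho-prenyl phenol cannot cyclise to a chroman and ring C is not opened.

**Compound list**
1 | 2,4-dihydroxyacetophenone | CC(=O)c1ccc(O)cc1O | starting material
2 | 1-[4-(benzyloxy)-2-hydroxyphenyl]ethan-1-one | CC(=O)c1ccc(OCc2ccccc2)cc1O | intermediate
3 | 4-(benzyloxy)benzaldehyde | O=Cc1ccc(OCc2ccccc2)cc1 | starting material
4 | 1-[4-(benzyloxy)-2-hydroxyphenyl]-3-[4-(benzyloxy)phenyl]-3-hydroxypropan-1-one (racemic aldol adduct, not isolated) | O=C(CC(O)c1ccc(OCc2ccccc2)cc1)c1ccc(OCc2ccccc2)cc1O | intermediate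
5 | (E)-1-[4-(benzyloxy)-2-hydroxyphenyl]-3-[4-(benzyloxy)phenyl]prop-2-en-1-one | O=C(/C=C/c1ccc(OCc2ccccc2)cc1)c1ccc(OCc2ccccc2)cc1O | intermediate
6 | 1-[4-(benzyloxy)-2-hydroxyphenyl]-2-[4-(benzyloxy)phenyl]-3,3-dimethoxypropan-1-one (racemic) | COC(OC)C(c1ccc(OCc2ccccc2)cc1)C(=O)c1ccc(OCc2ccccc2)cc1O | intermediate
7 | 7-(benzyloxy)-3-[4-(benzyloxy)phenyl]-2-methoxychroman-4-one (racemic diastereomer mixture, not isolated) | COC1Oc2cc(OCc3ccccc3)ccc2C(=O)C1c1ccc(OCc2ccccc2)cc1 | intermediate
8 | 7-(benzyloxy)-3-[4-(benzyloxy)phenyl]-4H-chromen-4-one | O=c1c(-c2ccc(OCc3ccccc3)cc2)coc2cc(OCc3ccccc3)ccc12 | intermediate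
9 | 3-[4-(benzyloxy)phenyl]-7-hydroxy-4H-chromen-4-one (half-debenzylated, not isolated; the 7-benzyl isomer behaves the same way) | O=c1c(-c2ccc(OCc3ccccc3)cc2)coc2cc(O)ccc12 | intermediate
10 | daidzein, 7-hydroxy-3-(4-hydroxyphenyl)-4H-chromen-4-one | O=c1c(-c2ccc(O)cc2)coc2cc(O)ccc12 | intermediate
11 | 7-(allyloxy)-3-(4-hydroxyphenyl)-4H-chromen-4-one | C=CCOc1ccc2c(=O)c(-c3ccc(O)cc3)coc2c1 | intermediate
12 | 7-(allyloxy)-3-[4-(triisopropylsilyloxy)phenyl]-4H-chromen-4-one | C=CCOc1ccc2c(=O)c(-c3ccc(O[Si](C(C)C)(C(C)C)C(C)C)cc3)coc2c1 | intermediate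
13 | 8-allyl-3-[4-(triisopropylsilyloxy)phenyl]-4H-chromene-4,7(8H)-dione (racemic Claisen dienone, not isolated) | O=C1C=CC2=C(OC=C(c3ccc(O[Si](C(C)C)(C(C)C)C(C)C)cc3)C2=O)C1CC=C | intermediate
14 | 8-allyl-7-hydroxy-3-[4-(triisopropylsilyloxy)phenyl]-4H-chromen-4-one | C=CCc1c(O)ccc2c(=O)c(-c3ccc(O[Si](C(C)C)(C(C)C)C(C)C)cc3)coc12 | intermediate
15 | 8-allyl-7-(allyloxy)-3-[4-(triisopropylsilyloxy)phenyl]-4H-chromen-4-one | C=CCOc1ccc2c(=O)c(-c3ccc(O[Si](C(C)C)(C(C)C)C(C)C)cc3)coc2c1CC=C | intermediate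
16 | 6,8-diallyl-3-[4-(triisopropylsilyloxy)phenyl]-4H-chromene-4,7(6H)-dione (racemic Claisen dienone, not isolated) | C=CCC1C=C2C(=O)C(c3ccc(O[Si](C(C)C)(C(C)C)C(C)C)cc3)=COC2=C(CC=C)C1=O | intermediate
17 | 6,8-diallyl-7-hydroxy-3-[4-(triisopropylsilyloxy)phenyl]-4H-chromen-4-one | C=CCc1cc2c(=O)c(-c3ccc(O[Si](C(C)C)(C(C)C)C(C)C)cc3)coc2c(CC=C)c1O | intermediate
18 | 8-allyl-7-hydroxy-6-(3-methylbut-2-en-1-yl)-3-[4-(triisopropylsilyloxy)phenyl]-4H-chromen-4-one (half-metathesised, not isolated; the 6-allyl-8-prenyl isomer behaves the same way) | CC(C)=CCc1cc2c(=O)c(-c3ccc(O[Si](C(C)C)(C(C)C)C(C)C)cc3)coc2c(CC=C)c1O | intermediate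
19 | 7-hydroxy-6,8-bis(3-methylbut-2-en-1-yl)-3-[4-(triisopropylsilyloxy)phenyl]-4H-chromen-4-one | CC(C)=CCc1cc2c(=O)c(-c3ccc(O[Si](C(C)C)(C(C)C)C(C)C)cc3)coc2c(CC=C(C)C)c1O | intermediate
20 | 7-hydroxy-3-(4-hydroxyphenyl)-6,8-bis(3-methylbut-2-en-1-yl)-4H-chromen-4-one | CC(C)=CCc1cc2c(=O)c(-c3ccc(O)cc3)coc2c(CC=C(C)C)c1O | target

**Totals**
Total step count: 12. Longest linear sequence: 12 steps (1 → 20); aldehyde 3 enters at step 2.

**Three steps most likely to fail**

Step 3 (oxidative aryl shift with trivalent thallium; aurone formation or ring oxidation can compete). The fallback sets out from chalcone 5 and comes back at daidzein 10. The chelated 2'-OH of 5 is benzylated (BnBr, K2CO3, DMF, 60 °C) to (E)-1-[2,4-bis(benzyloxy)phenyl]-3-[4-(benzyloxy)phenyl]prop-2-en-1-one F1. Weitz–Scheffer epoxidation (30% H2O2, aq. NaOH, MeOH/acetone, 0 °C to rt) gives the racemic trans-epoxide [2,4-bis(benzyloxy)phenyl]{3-[4-(benzyloxy)phenyl]oxiran-2-yl}methanone F2. BF3·OEt2 in CH2Cl2 at 0 °C opens the epoxide at the benzylic carbon and the aroyl group undergoes a 1,2-acyl shift to 3-[2,4-bis(benzyloxy)phenyl]-2-[4-(benzyloxy)phenyl]-3-oxopropanal F3. Hydrogenolysis (H2, 10% Pd/C, EtOAc/MeOH, trace HCl) removes the three benzyl groups, and the freed 2-hydroxyl condenses with the formyl group with loss of water to give 10.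

Step 10 (Claisen rearrangement to the less favoured C6 position; it is slower than step 8 and may stall or cause decomposition). The fallback sets out from phenol 14 and comes back at 17. It replaces the O-allylation and sigmatropic shift by direct ortho C-allylation: the sodium phenoxide of 14 (NaH, toluene) is heated with allyl bromide at 70 °C. In the non-polar medium the tight ion pair alkylates at carbon, and C6 is the only free ortho position. This fallback makes no compound outside the list, F0.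

Step 11 (double cross-metathesis next to a free phenol; incomplete second exchange or allyl-to-propenyl isomerisation). The fallback sets out from 17 and comes back at 19. Lemieux–Johnson cleavage of both terminal alkenes (OsO4 2 mol%, NaIO4 4.5 eq, 2,6-lutidine, dioxane/H2O, rt) gives 2,2'-{7-hydroxy-4-oxo-3-[4-(triisopropylsilyloxy)phenyl]-4H-chromene-6,8-diyl}diacetaldehyde F4, partly present as the lactol with the 7-OH. Wittig olefination with excess isopropylidenetriphenylphosphorane (from isopropyltriphenylphosphonium iodide and n-BuLi, THF, −78 to 0 °C) turns both aldehydes into prenyl groups and gives 19.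

**Further compounds**
F1 | step 3 | (E)-1-[2,4-bis(benzyloxy)phenyl]-3-[4-(benzyloxy)phenyl]prop-2-en-1-one | O=C(/C=C/c1ccc(OCc2ccccc2)cc1)c1ccc(OCc2ccccc2)cc1OCc1ccccc1
F2 | step 3 | [2,4-bis(benzyloxy)phenyl]{3-[4-(benzyloxy)phenyl]oxiran-2-yl}methanone (trans, racemic; one enantiomer drawn) | O=C([C@H]1O[C@@H]1c1ccc(OCc2ccccc2)cc1)c1ccc(OCc2ccccc2)cc1OCc1ccccc1
F3 | step 3 | 3-[2,4-bis(benzyloxy)phenyl]-2-[4-(benzyloxy)phenyl]-3-oxopropanal (racemic, enolisable) | O=CC(c1ccc(OCc2ccccc2)cc1)C(=O)c1ccc(OCc2ccccc2)cc1OCc1ccccc1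
F0 | step 10 | none | none
F4 | step 11 | 2,2'-{7-hydroxy-4-oxo-3-[4-(triisopropylsilyloxy)phenyl]-4H-chromene-6,8-diyl}diacetaldehyde | O=CCc1cc2c(=O)c(-c3ccc(O[Si](C(C)C)(C(C)C)C(C)C)cc3)coc2c(CC=O)c1O
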